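## Retrosynthetic overview

- The target is reached from a symmetric 4,6-dibenzyl-5-styrylresorcinol by mono-O-methylation, then one hydrogenation that saturates the stilbene and removes four O-benzyl groups.
- Ring A is the only ring built: its C4–C5 bond is formed by aldol cyclo-aromatisation of an open-chain styryl 1,3,5-triketone. The strategy rests on ring A being a resorcinol (C1 OMe, C2 H, C3 OH) whose three contiguous carbon substituents (4-hydroxybenzyl at C4 and C6, the ethylene bridge at C5) lie on the two α-carbons and the terminal acyl carbon of that triketone.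
- The triketone comes from C-acylation of the dianion of a symmetric 1,7-diarylheptane-3,5-dione with the ring B cinnamoyl Weinreb amide.
- The diketone comes from pentane-2,4-dione by two successive dianion benzylations with 4-(benzyloxy)benzyl chloride. The Weinreb amide comes from Suzuki coupling of the same chloride with a formylarylboronic acid, then Horner–Wadsworth–Emmons olefination. The four other benzene rings are bought.

Key step: step 6

Assumption: 4-(benzyloxy)-3-formylphenylboronic acid and the Weinreb phosphonate are taken as catalogue reagents. The target is achiral, so the only stereo-element handled is the E alkene of the cinnamoyl unit, which the last step erases.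

## Route

Step 1
Reactants: 1 pentane-2,4-dione; 2 4-(benzyloxy)benzyl chloride
Product: 3 6-[4-(benzyloxy)phenyl]hexane-2,4-dione
Conditions: LiN(i-Pr)2 (LDA, 2.2 equiv), THF, 0 °C; 2 (0.95 equiv), 0 °C to rt; 1 M HCl
Reagents that add atoms: none
Why: Hauser–Harris terminal alkylation of a β-diketone 1,3-dianion, which reacts by SN2 only at its terminal, most basic carbon, a slight deficit of the chloride holding the reaction at the monobenzyl stage.

Step 2
Reactants: 3 6-[4-(benzyloxy)phenyl]hexane-2,4-dione; 2 4-(benzyloxy)benzyl chloride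
Product: 4 1,7-bis[4-(benzyloxy)phenyl]heptane-3,5-dione
Conditions: LiN(i-Pr)2 (LDA, 2.1 equiv), THF, −78 to 0 °C; 2 (1.0 equiv), 0 °C to rt; 1 M HCl
Reagents that add atoms: none
Why: Second Hauser–Harris dianion alkylation, in which the 1,3-dianion of the unsymmetrical β-diketone should form by deprotonation of the methyl group in preference to the substituted methylene, so the SN2 benzylation goes to the other terminus and gives the symmetric diketone.

Step 3
Reactants: 5 4-(benzyloxy)-3-formylphenylboronic acid; 2 4-(benzyloxy)benzyl chloride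
Product: 6 2-(benzyloxy)-5-[4-(benzyloxy)benzyl]benzaldehyde
Conditions: Pd(OAc)2 (cat.), PPh3, K3PO4 (hydrated), toluene, 80 °C
Reagents that add atoms: none
Why: sp2–sp3 Suzuki–Miyaura coupling, in which the activated benzylic C–Cl bond adds oxidatively to zerovalent palladium (formed in the flask from Pd(OAc)2 and PPh3), the arylboronate transmetalates and the diarylmethane is released by reductive elimination; no β-hydrogen is present and the aldehyde and benzyl ethers are inert.

Step 4
Reactants: 6 2-(benzyloxy)-5-[4-(benzyloxy)benzyl]benzaldehyde; 7 diethyl [2-(methoxy(methyl)amino)-2-oxoethyl]phosphonate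
Product: 8 (E)-3-{2-(benzyloxy)-5-[4-(benzyloxy)benzyl]phenyl}-N-methoxy-N-methylprop-2-enamide
Conditions: NaH, THF, 0 °C to rt
Reagents that add atoms: none
Why: Horner–Wadsworth–Emmons olefination of a non-enolisable aryl aldehyde with a stabilised phosphonate anion, which should give the E alkene under the usual thermodynamic control.

Step 5
Reactants: 4 1,7-bis[4-(benzyloxy)phenyl]heptane-3,5-dione; 8 (E)-3-{2-(benzyloxy)-5-[4-(benzyloxy)benzyl]phenyl}-N-methoxy-N-methylprop-2-enamide
Product: 9 (E)-1-{2-(benzyloxy)-5-[4-(benzyloxy)benzyl]phenyl}-4-[4-(benzyloxy)benzyl]-9-[4-(benzyloxy)phenyl]non-1-ene-3,5,7-trione (racemic at C4, largely enolised)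
Conditions: 4 (2.0 equiv), LiN(i-Pr)2 (LDA, 4.1 equiv), THF, −78 to 0 °C; 8 (1.0 equiv), −78 to 0 °C; cold 0.5 M HCl to pH 4; excess 4 recovered
Reagents that add atoms: none
Why: Harris-type C-acylation of a β-diketone 1,3-dianion at its terminal carbanion by a Weinreb amide, where the hard carbanion should add 1,2 to the weakly Michael-accepting unsaturated amide and the N-methoxy-chelated lithium adduct resists over-addition until the quench, the excess dianion covering any proton transfer from triketone set free early.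

Step 6
Reactants: 9 (E)-1-{2-(benzyloxy)-5-[4-(benzyloxy)benzyl]phenyl}-4-[4-(benzyloxy)benzyl]-9-[4-(benzyloxy)phenyl]non-1-ene-3,5,7-trione
Product: 11 4,6-bis[4-(benzyloxy)benzyl]-5-[(E)-2-{2-(benzyloxy)-5-[4-(benzyloxy)benzyl]phenyl}ethenyl]benzene-1,3-diol, via cyclic aldol 10 (not isolated)
Conditions: 2 M aq. KOH (8 equiv), MeOH/THF (degassed), Ar, rt to 45 °C; then 1 M HCl, 0 °C
Reagents that add atoms: none
Why: Hydroxide brings 9 into its enolate manifold, in which the minor tautomer enolised towards chain carbon C8 (the CH2 that carries a 4-(benzyloxy)benzyl group) adds to the cinnamoyl carbonyl, chain carbon C3, and so forms the C4–C5 bond of ring A; loss of water from aldol 10 and enolisation of the two remaining carbonyls then give the resorcinol irreversibly. The closest known reaction type is the alkaline aldol cyclo-aromatisation of 1,3,5-triketones to 5-substituted resorcinols (diacetylacetone to orcinol), the laboratory counterpart of the stilbene-synthase fold. Ring A closes in a 6-(enolendo)-exo-trig mode. No stereocentre has to be controlled, because the three sp3 centres of 10 are destroyed on aromatisation. The step needs a single aldol mode, which is secured because the styryl side has no enolisable hydrogen and every other enolate–carbonyl pairing would give a four-membered ring. It also needs the aldol to prevail over the two 6-endo-trig conjugate closures of the chain C5 oxygen or the chain C6 carbon onto the styryl β-carbon; these additions of stabilised diketonates to a β-aryl enone should be reversible in warm alkali whereas dehydration and aromatisation are not, so material is expected to drain towards 11.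

Step 7
Reactants: 11 4,6-bis[4-(benzyloxy)benzyl]-5-[(E)-2-{2-(benzyloxy)-5-[4-(benzyloxy)benzyl]phenyl}ethenyl]benzene-1,3-diol
Product: 12 2,4-bis[4-(benzyloxy)benzyl]-3-[(E)-2-{2-(benzyloxy)-5-[4-(benzyloxy)benzyl]phenyl}ethenyl]-5-methoxyphenol
Conditions: MeI (1.0 equiv), K2CO3 (1.1 equiv), acetone, rt; recovered 11 recycled
Reagents that add atoms: iodomethane, CI
Why: Williamson O-methylation of a phenoxide, in which the two hydroxyl groups of 11 are constitutionally equivalent, so only the degree of methylation has to be held by limiting iodomethane, K2CO3 in acetone favouring O- over C-alkylation.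

Step 8
Reactants: 12 2,4-bis[4-(benzyloxy)benzyl]-3-[(E)-2-{2-(benzyloxy)-5-[4-(benzyloxy)benzyl]phenyl}ethenyl]-5-methoxyphenol
Product: 13 2,4-bis(4-hydroxybenzyl)-3-{2-[2-hydroxy-5-(4-hydroxybenzyl)phenyl]ethyl}-5-methoxyphenol (target, CNP0134121.0)
Conditions: H2 (1 atm), 10% Pd/C, EtOAc/MeOH, rt
Reagents that add atoms: none
Why: Heterogeneous catalytic hydrogenation should saturate the stilbene C=C and hydrogenolyse the four benzylic C–O bonds in one operation, the diarylmethane C–C bonds, the aryl methyl ether and the phenol rings being inert at 1 atm.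

## Compound list

1 | pentane-2,4-dione | CC(=O)CC(C)=O | starting material
2 | 4-(benzyloxy)benzyl chloride | ClCc1ccc(OCc2ccccc2)cc1 | starting material
3 | 6-[4-(benzyloxy)phenyl]hexane-2,4-dione | CC(=O)CC(=O)CCc1ccc(OCc2ccccc2)cc1 | intermediate
4 | 1,7-bis[4-(benzyloxy)phenyl]heptane-3,5-dione | O=C(CCc1ccc(OCc2ccccc2)cc1)CC(=O)CCc1ccc(OCc2ccccc2)cc1 | intermediate
5 | 4-(benzyloxy)-3-formylphenylboronic acid | O=Cc1cc(B(O)O)ccc1OCc1ccccc1 | starting material
6 | 2-(benzyloxy)-5-[4-(benzyloxy)benzyl]benzaldehyde | O=Cc1cc(Cc2ccc(OCc3ccccc3)cc2)ccc1OCc1ccccc1 | intermediate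
7 | diethyl [2-(methoxy(methyl)amino)-2-oxoethyl]phosphonate | CCOP(=O)(CC(=O)N(C)OC)OCC | starting material
8 | (E)-3-{2-(benzyloxy)-5-[4-(benzyloxy)benzyl]phenyl}-N-methoxy-N-methylprop-2-enamide | CON(C)C(=O)/C=C/c1cc(Cc2ccc(OCc3ccccc3)cc2)ccc1OCc1ccccc1 | intermediate
9 | (E)-1-{2-(benzyloxy)-5-[4-(benzyloxy)benzyl]phenyl}-4-[4-(benzyloxy)benzyl]-9-[4-(benzyloxy)phenyl]non-1-ene-3,5,7-trione (racemic) | O=C(CCc1ccc(OCc2ccccc2)cc1)CC(=O)C(Cc1ccc(OCc2ccccc2)cc1)C(=O)/C=C/c1cc(Cc2ccc(OCc3ccccc3)cc2)ccc1OCc1ccccc1 | intermediate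
10 | 4,6-bis[4-(benzyloxy)benzyl]-5-[(E)-2-{2-(benzyloxy)-5-[4-(benzyloxy)benzyl]phenyl}ethenyl]-5-hydroxycyclohexane-1,3-dione (cyclic aldol, diastereomer mixture) | O=C1CC(=O)C(Cc2ccc(OCc3ccccc3)cc2)C(O)(/C=C/c2cc(Cc3ccc(OCc4ccccc4)cc3)ccc2OCc2ccccc2)C1Cc1ccc(OCc2ccccc2)cc1 | intermediate
11 | 4,6-bis[4-(benzyloxy)benzyl]-5-[(E)-2-{2-(benzyloxy)-5-[4-(benzyloxy)benzyl]phenyl}ethenyl]benzene-1,3-diol | Oc1cc(O)c(Cc2ccc(OCc3ccccc3)cc2)c(/C=C/c2cc(Cc3ccc(OCc4ccccc4)cc3)ccc2OCc2ccccc2)c1Cc1ccc(OCc2ccccc2)cc1 | intermediate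
12 | 2,4-bis[4-(benzyloxy)benzyl]-3-[(E)-2-{2-(benzyloxy)-5-[4-(benzyloxy)benzyl]phenyl}ethenyl]-5-methoxyphenol | COc1cc(O)c(Cc2ccc(OCc3ccccc3)cc2)c(/C=C/c2cc(Cc3ccc(OCc4ccccc4)cc3)ccc2OCc2ccccc2)c1Cc1ccc(OCc2ccccc2)cc1 | intermediate
13 | 2,4-bis(4-hydroxybenzyl)-3-{2-[2-hydroxy-5-(4-hydroxybenzyl)phenyl]ethyl}-5-methoxyphenol | COc1cc(O)c(Cc2ccc(O)cc2)c(CCc2cc(Cc3ccc(O)cc3)ccc2O)c1Cc1ccc(O)cc1 | target

## Summary

Total step count: 8. Longest linear sequence: 6 steps (steps 1, 2, 5, 6, 7 and 8 from 1 and 2; the arm through steps 3, 4, 5, 6, 7 and 8 from 5 and 2 is equally long).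

Steps most likely to fail:

1. Step 6. The conjugate ring closures (6-endo addition of the central diketonate carbon or of its oxygen to the styryl β-carbon) may outrun the aldol and not revert, or hydroxide may fragment the triketone by retro-Claisen cleavage. The fallback sets out from 4 and 6 and comes back at 11; it closes ring A before the bridge is attached, on a terminal carbonyl that is neither enolisable nor a Michael acceptor. The dianion of 4 (LDA, THF) is acylated with methyl dimethoxyacetate to the dimethoxyacetyl triketone F1. Aqueous KOH should close ring A to the 5-(dimethoxymethyl)resorcinol F2, and dilute HCl in THF unmasks 2,6-bis[4-(benzyloxy)benzyl]-3,5-dihydroxybenzaldehyde F3. In parallel 6 is reduced with NaBH4 to the benzyl alcohol F4, converted with PBr3 into the benzyl bromide F5, and heated with P(OEt)3 (Michaelis–Arbuzov) to the diethyl benzylphosphonate F6. Horner–Wadsworth–Emmons olefination of F3 with F6 (excess KOt-Bu, DMF, both phenols carried as phenoxides) should give the E stilbene 11.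

2. Step 5. The dianion may add in the conjugate sense to the unsaturated amide, or be quenched by proton transfer before acylation is complete; the triketone may also begin to cyclise during the acidic work-up. The fallback sets out from 6 and 4 and comes back at 9; it replaces acylation by aldol addition and oxidation. Aldehyde 6 is homologated with (triphenylphosphoranylidene)acetaldehyde (toluene, 80 °C) to the E cinnamaldehyde F7. The dianion of 4 adds 1,2 to F7 at −78 °C to give the hydroxy diketone F8 as a diastereomer mixture. Oxidation of the allylic alcohol with Dess–Martin periodinane (NaHCO3, CH2Cl2) should give 9.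

3. Step 7. Methylation may run on to the dimethyl ether or stall, leaving a statistical mixture that has to be separated and recycled; C-methylation at C2 is a lesser risk. The fallback sets out from 11 and comes back at 13; it replaces partial methylation by exhaustive methylation and a self-limiting demethylation. Resorcinol 11 is methylated fully (excess MeI, K2CO3, DMF) to the dimethyl ether F9. Hydrogenation over Pd/C gives the tetraphenol dimethyl ether F10. NaSEt in DMF at 140 °C should then remove one methyl group only, because the ring A phenoxide formed by the first demethylation shuts down the second, giving 13.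

## Further compounds

F1 | step 6 | 3-[4-(benzyloxy)benzyl]-8-[4-(benzyloxy)phenyl]-1,1-dimethoxyoctane-2,4,6-trione | O=C(CCc1ccc(OCc2ccccc2)cc1)CC(=O)C(Cc1ccc(OCc2ccccc2)cc1)C(=O)C(OC)OC
F2 | step 6 | 4,6-bis[4-(benzyloxy)benzyl]-5-(dimethoxymethyl)benzene-1,3-diol | COC(OC)c1c(Cc2ccc(OCc3ccccc3)cc2)c(O)cc(O)c1Cc1ccc(OCc2ccccc2)cc1
F3 | step 6 | 2,6-bis[4-(benzyloxy)benzyl]-3,5-dihydroxybenzaldehyde | O=Cc1c(Cc2ccc(OCc3ccccc3)cc2)c(O)cc(O)c1Cc1ccc(OCc2ccccc2)cc1
F4 | step 6 | {2-(benzyloxy)-5-[4-(benzyloxy)benzyl]phenyl}methanol | OCc1cc(Cc2ccc(OCc3ccccc3)cc2)ccc1OCc1ccccc1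
F5 | step 6 | 1-(benzyloxy)-4-[4-(benzyloxy)benzyl]-2-(bromomethyl)benzene | BrCc1cc(Cc2ccc(OCc3ccccc3)cc2)ccc1OCc1ccccc1
F6 | step 6 | diethyl {2-(benzyloxy)-5-[4-(benzyloxy)benzyl]benzyl}phosphonate | CCOP(=O)(Cc1cc(Cc2ccc(OCc3ccccc3)cc2)ccc1OCc1ccccc1)OCC
F7 | step 5 | (E)-3-{2-(benzyloxy)-5-[4-(benzyloxy)benzyl]phenyl}prop-2-enal | O=C/C=C/c1cc(Cc2ccc(OCc3ccccc3)cc2)ccc1OCc1ccccc1
F8 | step 5 | (E)-1-{2-(benzyloxy)-5-[4-(benzyloxy)benzyl]phenyl}-4-[4-(benzyloxy)benzyl]-9-[4-(benzyloxy)phenyl]-3-hydroxynon-1-ene-5,7-dione (diastereomer mixture) | O=C(CCc1ccc(OCc2ccccc2)cc1)CC(=O)C(Cc1ccc(OCc2ccccc2)cc1)C(O)/C=C/c1cc(Cc2ccc(OCc3ccccc3)cc2)ccc1OCc1ccccc1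
F9 | step 7 | 2,4-bis[4-(benzyloxy)benzyl]-3-[(E)-2-{2-(benzyloxy)-5-[4-(benzyloxy)benzyl]phenyl}ethenyl]-1,5-dimethoxybenzene | COc1cc(OC)c(Cc2ccc(OCc3ccccc3)cc2)c(/C=C/c2cc(Cc3ccc(OCc4ccccc4)cc3)ccc2OCc2ccccc2)c1Cc1ccc(OCc2ccccc2)cc1
F10 | step 7 | 4-(4-hydroxybenzyl)-2-{2-[2,6-bis(4-hydroxybenzyl)-3,5-dimethoxyphenyl]ethyl}phenol | COc1cc(OC)c(Cc2ccc(O)cc2)c(CCc2cc(Cc3ccc(O)cc3)ccc2O)c1Cc1ccc(O)cc1
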